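The decalin (naphthalene numbering: ring A = C1, C2, C3, C4, C4a, C8a; ring B = C4a, C5, C6, C7, C8, C8a) is disconnected across the ring-fusion bond C4a–C8a and the bond C1–C2. Ring A, with its exocyclic C2=C(CH3)2 next to the side-chain carbon C1, is the retron of a vinylallene Diels–Alder reaction: an acyclic (E)-β-methyl enal tethered through C5–C8 to a dimethyl-substituted vinylallene should cyclise to close both rings, place the isopropylidene group and set C1, C4a and C8a in one operation, directed by the C5 and C6 stereocentres that stem from a lactone template. Chain extension, diimide reduction and phenol oxidation finish the route.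

Key step: step 11

Assumption: methyl hydrogen (R)-3-methylglutarate (3) is taken as a commercial chiral building block; atom numbers in the text are the naphthalene numbers of the decalin in the product.

Step 1
Reactants: 1 2,6-dimethylanisole
Product: 2 1-(bromomethyl)-2-methoxy-3-methylbenzene
Conditions: NBS (1.0 equiv), AIBN (cat.), PhCF3, 80 °C
Reagents that add atoms: N-bromosuccinimide, O=C1CCC(=O)N1Br
Why: Wohl–Ziegler radical benzylic bromination; the two methyl groups of 1 are equivalent, so only one monobromide can form, and one equivalent of NBS in a non-polar solvent under radical initiation should hold back dibromination and ring bromination.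

Step 2
Reactants: 3 methyl hydrogen (R)-3-methylglutarate
Product: 5 (R)-4-methyltetrahydro-2H-pyran-2-one, via hydroxy ester 4 (not isolated)
Conditions: BH3·SMe2, THF, 0 °C → rt; H2O; then TsOH (cat.), CH2Cl2, rt
Reagents that add atoms: none
Why: Borane reduces the free carboxylic acid chemoselectively beside the methyl ester and the δ-hydroxy ester lactonises under acid catalysis (reduction, then lactonisation), the stereocentre being untouched and becoming C4 of the lactone.

Step 3
Reactants: 5 (R)-4-methyltetrahydro-2H-pyran-2-one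
Product: 6 (3S,4R)-3,4-dimethyltetrahydro-2H-pyran-2-one
Conditions: LiN(iPr)2, THF, −78 °C; MeI, −78 → −40 °C
Reagents that add atoms: iodomethane, CI
Why: Enolate alkylation of the lactone lithium enolate should occur anti to the C4 methyl group and give mainly the trans isomer, although the configuration at C3 is of no consequence because this carbon is enolised again in step 4.

Step 4
Reactants: 6 (3S,4R)-3,4-dimethyltetrahydro-2H-pyran-2-one; 2 1-(bromomethyl)-2-methoxy-3-methylbenzene
Product: 7 (3S,4R)-3-(2-methoxy-3-methylbenzyl)-3,4-dimethyltetrahydro-2H-pyran-2-one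
Conditions: LiN(iPr)2, THF, −78 °C; DMPU; 2, −78 → −20 °C
Reagents that add atoms: none
Why: Enolate alkylation forming a quaternary carbon; the benzylic bromide should attack the tetrasubstituted enolate on the face opposite the C4 methyl group, which lies pseudoaxial to avoid A(1,2) strain with the enolate methyl group, so that the arylmethyl group ends trans and the C3 methyl cis to the C4 methyl (3S).

Step 5
Reactants: 7 (3S,4R)-3-(2-methoxy-3-methylbenzyl)-3,4-dimethyltetrahydro-2H-pyran-2-one
Product: 9 (3R,4S)-4-(2-methoxy-3-methylbenzyl)-3,4-dimethylhex-5-yn-1-ol, via lactol 8 (not isolated)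
Conditions: iBu2AlH, CH2Cl2, −78 °C; then MeOH, K2CO3, dimethyl (1-diazo-2-oxopropyl)phosphonate, −78 °C → rt; aq. KNaC4H4O6
Reagents that add atoms: dimethyl (1-diazo-2-oxopropyl)phosphonate, COP(=O)(OC)C(=[N+]=[N-])C(C)=O
Why: Half-reduction of the lactone to the lactol and Seyferth–Gilbert homologation of its open hydroxy aldehyde form with the Ohira–Bestmann reagent in one pot should give the terminal alkyne, the aldehyde carbon being attached to a quaternary carbon and therefore not epimerisable.

Step 6
Reactants: 9 (3R,4S)-4-(2-methoxy-3-methylbenzyl)-3,4-dimethylhex-5-yn-1-ol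
Product: 10 (3S,4R)-6-bromo-3-(2-methoxy-3-methylbenzyl)-3,4-dimethylhex-1-yne
Conditions: CBr4, PPh3, CH2Cl2, 0 °C
Reagents that add atoms: tetrabromomethane, BrC(Br)(Br)Br
Why: Appel reaction; the unhindered primary alcohol is converted into the bromide by SN2 displacement of the oxyphosphonium group without touching the alkyne or the stereocentres.

Step 7
Reactants: 10 (3S,4R)-6-bromo-3-(2-methoxy-3-methylbenzyl)-3,4-dimethylhex-1-yne; 11 3-chloro-3-methylbut-1-yne
Product: 14 (5E,7S,8R)-10-bromo-7-(2-methoxy-3-methylbenzyl)-2,7,8-trimethyldeca-2,3,5-triene, via alkenylzirconocene chloride 12 (not isolated), via alkenylzinc chloride 13 (not isolated)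
Conditions: Cp2Zr(H)Cl, THF, rt; ZnCl2, 0 °C; then 11, Pd(PPh3)4 (5 mol %), 0 °C → rt
Reagents that add atoms: none
Why: Syn hydrozirconation places zirconium on the terminal alkyne carbon with E geometry, transmetalation gives the alkenylzinc chloride, and zerovalent palladium adds to the tertiary propargylic chloride in SN2′ fashion to an allenylpalladium species that couples at the unhindered allene terminus with retention of the alkene geometry (Negishi coupling giving a vinylallene).

Step 8
Reactants: 14 (5E,7S,8R)-10-bromo-7-(2-methoxy-3-methylbenzyl)-2,7,8-trimethyldeca-2,3,5-triene; 15 ethyl but-2-ynoate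
Product: 19 ethyl (2E,6R,7S,8E)-7-(2-methoxy-3-methylbenzyl)-3,6,7,12-tetramethyltrideca-2,8,10,11-tetraenoate, via Grignard reagent 16 (not isolated), via alkylcopper 17 (not isolated), via alkenylcopper 18 (not isolated)
Conditions: Mg, THF, rt; CuBr·SMe2, −40 °C; 15, −78 °C; MeOH, then aq. NH4Cl, −78 °C
Reagents that add atoms: none
Why: The Grignard reagent is converted into the monoalkylcopper reagent, which adds syn across the triple bond of the 2-ynoate (carbocupration), and protonation of the alkenylcopper at −78 °C retains this geometry, so that the new chain is trans to the ester in the trisubstituted (E)-enoate.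

Step 9
Reactants: 19 ethyl (2E,6R,7S,8E)-7-(2-methoxy-3-methylbenzyl)-3,6,7,12-tetramethyltrideca-2,8,10,11-tetraenoate
Product: 20 (2E,6R,7S,8E)-7-(2-methoxy-3-methylbenzyl)-3,6,7,12-tetramethyltrideca-2,8,10,11-tetraen-1-ol
Conditions: iBu2AlH (2.2 equiv), CH2Cl2, −78 °C
Reagents that add atoms: none
Why: 1,2-Reduction of the conjugated ester by the aluminium hydride at low temperature should give the allylic alcohol without change of alkene geometry and without reaction of the vinylallene.

Step 10
Reactants: 20 (2E,6R,7S,8E)-7-(2-methoxy-3-methylbenzyl)-3,6,7,12-tetramethyltrideca-2,8,10,11-tetraen-1-ol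
Product: 21 (2E,6R,7S,8E)-7-(2-methoxy-3-methylbenzyl)-3,6,7,12-tetramethyltrideca-2,8,10,11-tetraenal
Conditions: activated MnO2, CH2Cl2, 0 °C → rt
Reagents that add atoms: none
Why: Allylic oxidation with MnO2 under neutral conditions should give the enal with retention of the E geometry and leave the vinylallene intact.

Step 11
Reactants: 21 (2E,6R,7S,8E)-7-(2-methoxy-3-methylbenzyl)-3,6,7,12-tetramethyltrideca-2,8,10,11-tetraenal
Product: 22 (1S,4aR,5S,6R,8aR)-5-(2-methoxy-3-methylbenzyl)-5,6,8a-trimethyl-2-(propan-2-ylidene)-1,2,4a,5,6,7,8,8a-octahydronaphthalene-1-carbaldehyde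
Conditions: toluene (0.01 M), BHT (cat.), 110 °C, sealed tube
Reagents that add atoms: none
Why: Thermal, concerted, suprafacial [4+2] cycloaddition (intramolecular Diels–Alder reaction of a vinylallene, the closest known class being vinylallene cycloadditions that give 3-alkylidenecyclohexenes), in which the diene is C4a=C4–C3=C2 of the vinylallene and the dienophile is the enal double bond C8a=C1, so that the bonds C4a–C8a and C1–C2 form together. Ring B closes through the four-atom tether C5–C8 as a six-membered ring fused at the new C4a–C8a bond, and ring A is the cyclohexene made by the cycloaddition itself, its C2=C(CH3)2 unit being the untouched distal double bond of the allene. The C8a methyl and the C1 formyl group become cis because of the E geometry of the enal, and the hydrogen at C4a ends trans to the C8a methyl because the formyl group is endo and the tether exo, an arrangement favoured by secondary orbital overlap and enforced by the allene methyl group on the reacting face, which would clash with an exo formyl group. The diene face is chosen by the tether stereocentres C5 and C6: in the chair-like transition state that leads to 22 the C6 methyl and the arylmethyl group are equatorial and only the C5 methyl is axial, whereas attack on the other face would place the C6 methyl and the arylmethyl group axial. The step thus needs endo and facial selectivity, the first secured by the allene terminus and the (E)-enal and the second by the C5/C6 substitution, while regiochemistry is fixed by the tether length.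

Step 12
Reactants: 22 (1S,4aR,5S,6R,8aR)-5-(2-methoxy-3-methylbenzyl)-5,6,8a-trimethyl-2-(propan-2-ylidene)-1,2,4a,5,6,7,8,8a-octahydronaphthalene-1-carbaldehyde
Product: 23 methyl (2E)-3-[(1S,4aR,5S,6R,8aR)-5-(2-methoxy-3-methylbenzyl)-5,6,8a-trimethyl-2-(propan-2-ylidene)-1,2,4a,5,6,7,8,8a-octahydronaphthalen-1-yl]prop-2-enoate
Conditions: Ph3P=CHCO2Me, toluene, 80 °C (crude 22 used at once)
Reagents that add atoms: methyl (triphenylphosphoranylidene)acetate, COC(=O)C=P(c1ccccc1)(c1ccccc1)c1ccccc1
Why: Wittig reaction of the hindered aldehyde with the stabilised ylide should give the (E)-enoate and, being free of added base, should neither epimerise C1 nor move the C2 double bond into conjugation.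

Step 13
Reactants: 23 methyl (2E)-3-[(1S,4aR,5S,6R,8aR)-5-(2-methoxy-3-methylbenzyl)-5,6,8a-trimethyl-2-(propan-2-ylidene)-1,2,4a,5,6,7,8,8a-octahydronaphthalen-1-yl]prop-2-enoate
Product: 24 methyl 3-[(1S,4aR,5S,6R,8aR)-5-(2-methoxy-3-methylbenzyl)-5,6,8a-trimethyl-2-(propan-2-ylidene)decahydronaphthalen-1-yl]propanoate
Conditions: 2-nitrobenzenesulfonylhydrazide (excess, in portions), Et3N, CH2Cl2, rt
Reagents that add atoms: none
Why: Diimide reduction; diimide transfers hydrogen in a concerted syn fashion to the disubstituted C3=C4 and side-chain double bonds but should not reduce the tetrasubstituted isopropylidene double bond or the arene, and no stereocentre is formed.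

Step 14
Reactants: 24 methyl 3-[(1S,4aR,5S,6R,8aR)-5-(2-methoxy-3-methylbenzyl)-5,6,8a-trimethyl-2-(propan-2-ylidene)decahydronaphthalen-1-yl]propanoate
Product: 25 3-[(1S,4aR,5S,6R,8aR)-5-(2-hydroxy-3-methylbenzyl)-5,6,8a-trimethyl-2-(propan-2-ylidene)decahydronaphthalen-1-yl]propanoic acid
Conditions: NaSEt, DMF, 130 °C; then aq. HCl, 0 °C
Reagents that add atoms: none
Why: Nucleophilic demethylation; ethanethiolate should cleave both the hindered aryl methyl ether and the methyl ester by SN2 attack at the methyl carbon, which frees the phenol and the acid in one operation without acid that could move the isopropylidene double bond.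

Step 15
Reactants: 25 3-[(1S,4aR,5S,6R,8aR)-5-(2-hydroxy-3-methylbenzyl)-5,6,8a-trimethyl-2-(propan-2-ylidene)decahydronaphthalen-1-yl]propanoic acid
Product: 26 target
Conditions: K2[ON(SO3)2] (Fremy's salt, 2.5 equiv), KH2PO4, acetone/H2O, rt
Reagents that add atoms: dipotassium nitrosodisulfonate, [K+].[K+].[O]N(S(=O)(=O)[O-])S(=O)(=O)[O-]
Why: Teuber oxidation; the 2,6-dialkylphenol with a free para position should be oxidised by two equivalents of the nitrosodisulfonate radical to the 1,4-benzoquinone, the tetrasubstituted alkene and the carboxylic acid being inert.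

Compound list

1 | 2,6-dimethylanisole | COc1c(C)cccc1C | starting material
2 | 1-(bromomethyl)-2-methoxy-3-methylbenzene | COc1c(C)cccc1CBr | intermediate
3 | methyl hydrogen (R)-3-methylglutarate | COC(=O)C[C@H](C)CC(=O)O | starting material
4 | methyl (R)-5-hydroxy-3-methylpentanoate | COC(=O)C[C@H](C)CCO | intermediate (not isolated)
5 | (R)-4-methyltetrahydro-2H-pyran-2-one | O=C1C[C@H](C)CCO1 | intermediate
6 | (3S,4R)-3,4-dimethyltetrahydro-2H-pyran-2-one | O=C1[C@@H](C)[C@H](C)CCO1 | intermediate
7 | (3S,4R)-3-(2-methoxy-3-methylbenzyl)-3,4-dimethyltetrahydro-2H-pyran-2-one | COc1c(C)cccc1C[C@@]1(C)[C@H](C)CCOC1=O | intermediate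
8 | (3S,4R)-3-(2-methoxy-3-methylbenzyl)-3,4-dimethyltetrahydro-2H-pyran-2-ol (lactol, anomer mixture) | COc1c(C)cccc1C[C@@]1(C)[C@H](C)CCOC1O | intermediate (not isolated)
9 | (3R,4S)-4-(2-methoxy-3-methylbenzyl)-3,4-dimethylhex-5-yn-1-ol | COc1c(C)cccc1C[C@](C)(C#C)[C@H](C)CCO | intermediate
10 | (3S,4R)-6-bromo-3-(2-methoxy-3-methylbenzyl)-3,4-dimethylhex-1-yne | COc1c(C)cccc1C[C@](C)(C#C)[C@H](C)CCBr | intermediate
11 | 3-chloro-3-methylbut-1-yne | CC(C)(Cl)C#C | starting material
12 | chlorobis(cyclopentadienyl)[(1E,3S,4R)-6-bromo-3-(2-methoxy-3-methylbenzyl)-3,4-dimethylhex-1-en-1-yl]zirconium | COc1c(C)cccc1C[C@](C)(/C=C/[Zr](Cl)(C1C=CC=C1)C1C=CC=C1)[C@H](C)CCBr | intermediate (not isolated)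
13 | [(1E,3S,4R)-6-bromo-3-(2-methoxy-3-methylbenzyl)-3,4-dimethylhex-1-en-1-yl]zinc chloride | COc1c(C)cccc1C[C@](C)(/C=C/[Zn]Cl)[C@H](C)CCBr | intermediate (not isolated)
14 | (5E,7S,8R)-10-bromo-7-(2-methoxy-3-methylbenzyl)-2,7,8-trimethyldeca-2,3,5-triene | COc1c(C)cccc1C[C@](C)(/C=C/C=C=C(C)C)[C@H](C)CCBr | intermediate
15 | ethyl but-2-ynoate | CC#CC(=O)OCC | starting material
16 | [(3R,4S,5E)-4-(2-methoxy-3-methylbenzyl)-3,4,9-trimethyldeca-5,7,8-trien-1-yl]magnesium bromide | COc1c(C)cccc1C[C@](C)(/C=C/C=C=C(C)C)[C@H](C)CC[Mg]Br | intermediate (not isolated)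
17 | [(3R,4S,5E)-4-(2-methoxy-3-methylbenzyl)-3,4,9-trimethyldeca-5,7,8-trien-1-yl]copper | COc1c(C)cccc1C[C@](C)(/C=C/C=C=C(C)C)[C@H](C)CC[Cu] | intermediate (not isolated)
18 | ethyl (2Z,6R,7S,8E)-2-cuprio-7-(2-methoxy-3-methylbenzyl)-3,6,7,12-tetramethyltrideca-2,8,10,11-tetraenoate | COc1c(C)cccc1C[C@](C)(/C=C/C=C=C(C)C)[C@H](C)CC/C(C)=C(\[Cu])C(=O)OCC | intermediate (not isolated)
19 | ethyl (2E,6R,7S,8E)-7-(2-methoxy-3-methylbenzyl)-3,6,7,12-tetramethyltrideca-2,8,10,11-tetraenoate | COc1c(C)cccc1C[C@](C)(/C=C/C=C=C(C)C)[C@H](C)CC/C(C)=C/C(=O)OCC | intermediate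
20 | (2E,6R,7S,8E)-7-(2-methoxy-3-methylbenzyl)-3,6,7,12-tetramethyltrideca-2,8,10,11-tetraen-1-ol | COc1c(C)cccc1C[C@](C)(/C=C/C=C=C(C)C)[C@H](C)CC/C(C)=C/CO | intermediate
21 | (2E,6R,7S,8E)-7-(2-methoxy-3-methylbenzyl)-3,6,7,12-tetramethyltrideca-2,8,10,11-tetraenal | COc1c(C)cccc1C[C@](C)(/C=C/C=C=C(C)C)[C@H](C)CC/C(C)=C/C=O | intermediate
22 | (1S,4aR,5S,6R,8aR)-5-(2-methoxy-3-methylbenzyl)-5,6,8a-trimethyl-2-(propan-2-ylidene)-1,2,4a,5,6,7,8,8a-octahydronaphthalene-1-carbaldehyde | COc1c(C)cccc1C[C@]2(C)[C@H]3C=CC(=C(C)C)[C@@H](C=O)[C@]3(C)CC[C@H]2C | intermediate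
23 | methyl (2E)-3-[(1S,4aR,5S,6R,8aR)-5-(2-methoxy-3-methylbenzyl)-5,6,8a-trimethyl-2-(propan-2-ylidene)-1,2,4a,5,6,7,8,8a-octahydronaphthalen-1-yl]prop-2-enoate | COc1c(C)cccc1C[C@]2(C)[C@H]3C=CC(=C(C)C)[C@@H](/C=C/C(=O)OC)[C@]3(C)CC[C@H]2C | intermediate
24 | methyl 3-[(1S,4aR,5S,6R,8aR)-5-(2-methoxy-3-methylbenzyl)-5,6,8a-trimethyl-2-(propan-2-ylidene)decahydronaphthalen-1-yl]propanoate | COc1c(C)cccc1C[C@]2(C)[C@H]3CCC(=C(C)C)[C@@H](CCC(=O)OC)[C@]3(C)CC[C@H]2C | intermediate
25 | 3-[(1S,4aR,5S,6R,8aR)-5-(2-hydroxy-3-methylbenzyl)-5,6,8a-trimethyl-2-(propan-2-ylidene)decahydronaphthalen-1-yl]propanoic acid | Cc1cccc(C[C@]2(C)[C@H]3CCC(=C(C)C)[C@@H](CCC(=O)O)[C@]3(C)CC[C@H]2C)c1O | intermediate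
26 | 3-[(1S,4aR,5S,6R,8aR)-5,6,8a-trimethyl-5-[(5-methyl-3,6-dioxocyclohexa-1,4-dien-1-yl)methyl]-2-(propan-2-ylidene)decahydronaphthalen-1-yl]propanoic acid | CC1=CC(=O)C=C(C[C@]2(C)[C@H]3CCC(=C(C)C)[C@@H](CCC(=O)O)[C@]3(C)CC[C@H]2C)C1=O | target

Total step count: 15.
Longest linear sequence: 14 steps (steps 2 to 15, from 3).

Steps most likely to fail

Step 11. The cycloaddition may be slow, because the dienophile is β,β-disubstituted and one allene methyl group lies on the reacting face. Prolonged heating could then move the C2 double bond of the product aldehyde into conjugation, epimerise C1, or let the vinylallene oligomerise. The fallback moves the cycloaddition to the ester stage and sets out from 19. Heating 19 in 1,2-dichlorobenzene at 170 °C should give ethyl (1S,4aR,5S,6R,8aR)-5-(2-methoxy-3-methylbenzyl)-5,6,8a-trimethyl-2-(propan-2-ylidene)-1,2,4a,5,6,7,8,8a-octahydronaphthalene-1-carboxylate F1, which cannot drift into conjugation as easily. LiAlH4 then gives [(1S,4aR,5S,6R,8aR)-5-(2-methoxy-3-methylbenzyl)-5,6,8a-trimethyl-2-(propan-2-ylidene)-1,2,4a,5,6,7,8,8a-octahydronaphthalen-1-yl]methanol F2. Dess–Martin periodinane oxidation returns to the route at 22, which is taken directly into step 12.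

Step 8. Magnesium insertion passes through a carbon radical and an organomagnesium that sit five atoms from the dienyl system, so ring closure onto it may compete. The alkenylcopper may also lose its geometry before the quench. The fallback avoids both and sets out from 14. NaI in acetone gives (5E,7S,8R)-10-iodo-7-(2-methoxy-3-methylbenzyl)-2,7,8-trimethyldeca-2,3,5-triene F3. Iodine–lithium exchange with t-BuLi at −78 °C followed by ZnCl2 gives [(3R,4S,5E)-4-(2-methoxy-3-methylbenzyl)-3,4,9-trimethyldeca-5,7,8-trien-1-yl]zinc chloride F4 without radical intermediates. Negishi coupling catalysed by Pd(dppf)Cl2 with ethyl (E)-3-{[(trifluoromethyl)sulfonyl]oxy}but-2-enoate F5 (from ethyl acetoacetate, Tf2O and aqueous Me4NOH) should proceed with retention of the triflate geometry and return to the route at 19.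

Step 7. Hydrozirconation of the hindered alkyne may be incomplete. The palladium step may give the propargylic instead of the allenic coupling product, or the vinylallene may dimerise under the coupling conditions. The fallback builds the allene by reduction instead of coupling and sets out from 10. Cp2Zr(H)Cl followed by I2 gives 1-{(2S,3R)-5-bromo-2-[(E)-2-iodoethenyl]-2,3-dimethylpentyl}-2-methoxy-3-methylbenzene F6. Sonogashira coupling (Pd(PPh3)2Cl2, CuI, Et3N) with 2-methylbut-3-yn-2-ol gives (5E,7S,8R)-10-bromo-7-(2-methoxy-3-methylbenzyl)-2,7,8-trimethyldec-5-en-3-yn-2-ol F7. LiN(SiMe3)2 and ClCO2Me give (5E,7S,8R)-10-bromo-7-(2-methoxy-3-methylbenzyl)-2,7,8-trimethyldec-5-en-3-yn-2-yl methyl carbonate F8. Palladium-catalysed hydrogenolysis with HCO2NH4 (Pd2(dba)3, PBu3) delivers hydride in SN2′ fashion and returns to the route at 14.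

Further compounds

F1 | step 11 | ethyl (1S,4aR,5S,6R,8aR)-5-(2-methoxy-3-methylbenzyl)-5,6,8a-trimethyl-2-(propan-2-ylidene)-1,2,4a,5,6,7,8,8a-octahydronaphthalene-1-carboxylate | COc1c(C)cccc1C[C@]2(C)[C@H]3C=CC(=C(C)C)[C@@H](C(=O)OCC)[C@]3(C)CC[C@H]2C
F2 | step 11 | [(1S,4aR,5S,6R,8aR)-5-(2-methoxy-3-methylbenzyl)-5,6,8a-trimethyl-2-(propan-2-ylidene)-1,2,4a,5,6,7,8,8a-octahydronaphthalen-1-yl]methanol | COc1c(C)cccc1C[C@]2(C)[C@H]3C=CC(=C(C)C)[C@@H](CO)[C@]3(C)CC[C@H]2C
F3 | step 8 | (5E,7S,8R)-10-iodo-7-(2-methoxy-3-methylbenzyl)-2,7,8-trimethyldeca-2,3,5-triene | COc1c(C)cccc1C[C@](C)(/C=C/C=C=C(C)C)[C@H](C)CCI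
F4 | step 8 | [(3R,4S,5E)-4-(2-methoxy-3-methylbenzyl)-3,4,9-trimethyldeca-5,7,8-trien-1-yl]zinc chloride | COc1c(C)cccc1C[C@](C)(/C=C/C=C=C(C)C)[C@H](C)CC[Zn]Cl
F5 | step 8 | ethyl (E)-3-{[(trifluoromethyl)sulfonyl]oxy}but-2-enoate | CCOC(=O)/C=C(\C)OS(=O)(=O)C(F)(F)F
F6 | step 7 | 1-{(2S,3R)-5-bromo-2-[(E)-2-iodoethenyl]-2,3-dimethylpentyl}-2-methoxy-3-methylbenzene | COc1c(C)cccc1C[C@](C)(/C=C/I)[C@H](C)CCBr
F7 | step 7 | (5E,7S,8R)-10-bromo-7-(2-methoxy-3-methylbenzyl)-2,7,8-trimethyldec-5-en-3-yn-2-ol | COc1c(C)cccc1C[C@](C)(/C=C/C#CC(C)(C)O)[C@H](C)CCBr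
F8 | step 7 | (5E,7S,8R)-10-bromo-7-(2-methoxy-3-methylbenzyl)-2,7,8-trimethyldec-5-en-3-yn-2-yl methyl carbonate | COc1c(C)cccc1C[C@](C)(/C=C/C#CC(C)(C)OC(=O)OC)[C@H](C)CCBr
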